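**Assumption:** C2 of the target is S, as read from the SMILES; the compound is (2S)-5,7-dihydroxy-2-(8-hydroxy-2,2-dimethyl-2H-chromen-6-yl)chroman-4-one (sigmoidin C). Simple reagents (MOMCl, TBSCl, MeNHOMe·HCl) are given with SMILES in each step and are not numbered.

## Retrosynthetic overview

1. Target ⇐ removal of three MOM ethers from the (2S)-flavanone 16. The pyranone C-ring is closed last, by intramolecular Mitsunobu etherification (inversion) of an (R)-benzylic carbinol by the 2'-phenol.
2. Open-chain β-hydroxy ketone ⇐ 2,4,6-tris(MOM-oxy)phenyllithium (from phloroglucinol) + (R)-β-silyloxy Weinreb amide (forms C4–C4a).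
3. The (R)-carbinol, the only stereocentre, ⇐ ketoreductase reduction of an achiral aryl β-keto ester.
4. β-Keto ester ⇐ chromenyl methyl ketone + diethyl carbonate. The 2,2-dimethylchromene ⇐ aryl 1,1-dimethylpropargyl ether (Claisen/6π) from 3',4'-dihydroxyacetophenone.
5. Ring order: B-ring pyran (chromene) first, then attachment of the A-ring, then the flavanone C-ring.

## Route

**Step 1**
Reactants: 1, 1-(3,4-dihydroxyphenyl)ethan-1-one
Product: 2, 1-[4-hydroxy-3-(methoxymethoxy)phenyl]ethan-1-one
Conditions: NaH (2.1 equiv), DMF, 0 °C; then MOMCl (1.0 equiv), 0 °C → rt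
Reagents that add atoms: chloromethyl methyl ether, COCCl
Why: In the catecholate dianion the 3-oxyanion (not conjugated to the acetyl group) is the more nucleophilic site, so one equivalent of electrophile gives the 3-O-MOM ether (regioselective Williamson O-alkylation via the dianion).

**Step 2**
Reactants: 2; 3, 3-chloro-3-methylbut-1-yne
Product: 4, 1-{3-(methoxymethoxy)-4-[(2-methylbut-3-yn-2-yl)oxy]phenyl}ethan-1-one
Conditions: 3 (1.5 equiv), DBU, CuCl2·2H2O (1 mol%), MeCN, 0 °C → rt
Reagents that add atoms: 3-chloro-3-methylbut-1-yne (3), CC(C)(Cl)C#C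
Why: Copper-catalysed propargylic substitution makes the hindered tertiary aryl propargyl ether from the only free (acidic, para-acyl) phenol.

**Step 3**
Reactants: 4
Product: 5, 1-[8-(methoxymethoxy)-2,2-dimethyl-2H-chromen-6-yl]ethan-1-one
Conditions: PhNEt2, 185 °C
Reagents that add atoms: none
Why: Aromatic propargyl Claisen rearrangement to the only free ortho carbon, then 1,5-H shift and 6π-oxa-electrocyclisation, gives the 2,2-dimethylchromene with the oxygens at C8 and C8a as required.

**Step 4**
Reactants: 5; 6, diethyl carbonate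
Product: 7, ethyl 3-[8-(methoxymethoxy)-2,2-dimethyl-2H-chromen-6-yl]-3-oxopropanoate
Conditions: NaH (2.5 equiv), (EtO)2CO (4 equiv), THF, reflux; AcOH quench
Reagents that add atoms: diethyl carbonate (6), CCOC(=O)OCC
Why: Claisen-type C-acylation of the methyl ketone enolate, driven by deprotonation of the β-keto ester product; the MOM ether and chromene are inert to base.

**Step 5**
Reactants: 7
Product: 8, ethyl (3R)-3-hydroxy-3-[8-(methoxymethoxy)-2,2-dimethyl-2H-chromen-6-yl]propanoate
Conditions: (R)-selective ketoreductase (KRED, NADPH-dependent alcohol dehydrogenase, picked from a commercial panel), NADP+ (cat.), i-PrOH (15% v/v), KPi pH 7.0, 10% DMSO, 30 °C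
Reagents that add atoms: none
Why: The ketoreductase delivers hydride to the Si face of the aryl ketone with i-PrOH-driven cofactor recycling, setting the only stereocentre as R (catalytic asymmetric biocatalytic carbonyl reduction; the ester and alkene are untouched).

**Step 6**
Reactants: 8
Product: 9, ethyl (3R)-3-[(tert-butyldimethylsilyl)oxy]-3-[8-(methoxymethoxy)-2,2-dimethyl-2H-chromen-6-yl]propanoate
Conditions: TBSCl, imidazole, DMF, rt
Reagents that add atoms: tert-butyldimethylsilyl chloride, CC(C)(C)[Si](C)(C)Cl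
Why: Silylation of the secondary alcohol blocks retro-aldol and elimination pathways in the organometallic steps and does not touch the stereocentre.

**Step 7**
Reactants: 9
Product: 10, (3R)-3-[(tert-butyldimethylsilyl)oxy]-N-methoxy-N-methyl-3-[8-(methoxymethoxy)-2,2-dimethyl-2H-chromen-6-yl]propanamide
Conditions: MeNH(OMe)·HCl, i-PrMgCl, THF, −20 → 0 °C
Reagents that add atoms: N,O-dimethylhydroxylamine hydrochloride, CNOC.Cl
Why: The magnesium amide converts the ester directly into the Weinreb amide (ester aminolysis) under conditions too mild to enolise and eliminate the β-silyloxy group.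

**Step 8**
Reactants: 11, benzene-1,3,5-triol (phloroglucinol)
Product: 12, 1,3,5-tris(methoxymethoxy)benzene
Conditions: NaH (3.6 equiv), MOMCl (3.6 equiv), DMF, 0 °C → rt
Reagents that add atoms: chloromethyl methyl ether, COCCl
Why: Exhaustive O-alkylation with the hard electrophile MOMCl gives the tris-acetal, whose three ring C–H positions are equivalent and each flanked by two directing groups.

**Step 9**
Reactants: 12 (2.0 equiv); 10
Product: 13, (3R)-3-[(tert-butyldimethylsilyl)oxy]-3-[8-(methoxymethoxy)-2,2-dimethyl-2H-chromen-6-yl]-1-[2,4,6-tris(methoxymethoxy)phenyl]propan-1-one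
Conditions: 12, n-BuLi (1.9 equiv), THF, 0 °C; then 10, −78 → 0 °C; NH4Cl (aq)
Reagents that add atoms: none (both fragments are numbered reactants)
Why: Directed ortho-lithiation between two OMOM groups gives the aryllithium, which adds once to the Weinreb amide through the stable chelated tetrahedral intermediate to give the aryl ketone (C4–C4a bond) without touching the stereocentre.

**Step 10**
Reactants: 13
Product: 14, (3R)-3-[(tert-butyldimethylsilyl)oxy]-1-[2-hydroxy-4,6-bis(methoxymethoxy)phenyl]-3-[8-(methoxymethoxy)-2,2-dimethyl-2H-chromen-6-yl]propan-1-one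
Conditions: MgBr2·OEt2 (2.5 equiv), Et2O/CH2Cl2, 0 °C → rt
Reagents that add atoms: none
Why: Chelation of Mg between the ketone and one ortho-OMOM oxygen activates only that acetal (chelation-controlled Lewis-acid cleavage), while the aprotic medium and the silyl ether keep the benzylic centre from ionising.

**Step 11**
Reactants: 14
Product: 15, (3R)-3-hydroxy-1-[2-hydroxy-4,6-bis(methoxymethoxy)phenyl]-3-[8-(methoxymethoxy)-2,2-dimethyl-2H-chromen-6-yl]propan-1-one
Conditions: HF·pyridine, pyridine, THF, 0 °C → rt
Reagents that add atoms: none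
Why: Buffered fluoride desilylation frees the carbinol without the base that would trigger β-elimination or retro-aldol, and without acid strong enough to cleave MOM or ionise the benzylic alcohol.

**Step 12**
Reactants: 15
Product: 16, (2S)-5,7-bis(methoxymethoxy)-2-[8-(methoxymethoxy)-2,2-dimethyl-2H-chromen-6-yl]-2,3-dihydro-4H-chromen-4-one
Conditions: PPh3, DIAD (1.5 equiv each), toluene (0.02 M), −20 → 0 °C
Reagents that add atoms: none
Why: Intramolecular Mitsunobu etherification: the 2'-phenol displaces the oxyphosphonium in a 6-exo-tet SN2 with clean inversion (3R → 2S), the β-acyl group and the cold non-polar medium disfavouring ionisation.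

**Step 13**
Reactants: 16
Product: 17, (2S)-5,7-dihydroxy-2-(8-hydroxy-2,2-dimethyl-2H-chromen-6-yl)-2,3-dihydro-4H-chromen-4-one (target)
Conditions: 2 M HCl (aq), MeOH/THF, 45 °C
Reagents that add atoms: none
Why: Acid-catalysed acetal hydrolysis removes all three MOM groups; flavanone C2 is configurationally stable in acid (racemisation is base-mediated) and the chromene tolerates dilute methanolic HCl.

## Compound list

1 | 1-(3,4-dihydroxyphenyl)ethan-1-one | CC(=O)c1ccc(O)c(O)c1 | starting material
2 | 1-[4-hydroxy-3-(methoxymethoxy)phenyl]ethan-1-one | CC(=O)c1ccc(O)c(OCOC)c1 | intermediate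
3 | 3-chloro-3-methylbut-1-yne | CC(C)(Cl)C#C | starting material
4 | 1-{3-(methoxymethoxy)-4-[(2-methylbut-3-yn-2-yl)oxy]phenyl}ethan-1-one | CC(=O)c1ccc(OC(C)(C)C#C)c(OCOC)c1 | intermediate
5 | 1-[8-(methoxymethoxy)-2,2-dimethyl-2H-chromen-6-yl]ethan-1-one | CC(=O)c1cc2C=CC(C)(C)Oc2c(OCOC)c1 | intermediate
6 | diethyl carbonate | CCOC(=O)OCC | starting material
7 | ethyl 3-[8-(methoxymethoxy)-2,2-dimethyl-2H-chromen-6-yl]-3-oxopropanoate | CCOC(=O)CC(=O)c1cc2C=CC(C)(C)Oc2c(OCOC)c1 | intermediate
8 | ethyl (3R)-3-hydroxy-3-[8-(methoxymethoxy)-2,2-dimethyl-2H-chromen-6-yl]propanoate | CCOC(=O)C[C@@H](O)c1cc2C=CC(C)(C)Oc2c(OCOC)c1 | intermediate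
9 | ethyl (3R)-3-[(tert-butyldimethylsilyl)oxy]-3-[8-(methoxymethoxy)-2,2-dimethyl-2H-chromen-6-yl]propanoate | CCOC(=O)C[C@@H](O[Si](C)(C)C(C)(C)C)c1cc2C=CC(C)(C)Oc2c(OCOC)c1 | intermediate
10 | (3R)-3-[(tert-butyldimethylsilyl)oxy]-N-methoxy-N-methyl-3-[8-(methoxymethoxy)-2,2-dimethyl-2H-chromen-6-yl]propanamide | CON(C)C(=O)C[C@@H](O[Si](C)(C)C(C)(C)C)c1cc2C=CC(C)(C)Oc2c(OCOC)c1 | intermediate
11 | benzene-1,3,5-triol (phloroglucinol) | Oc1cc(O)cc(O)c1 | starting material
12 | 1,3,5-tris(methoxymethoxy)benzene | COCOc1cc(OCOC)cc(OCOC)c1 | intermediate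
13 | (3R)-3-[(tert-butyldimethylsilyl)oxy]-3-[8-(methoxymethoxy)-2,2-dimethyl-2H-chromen-6-yl]-1-[2,4,6-tris(methoxymethoxy)phenyl]propan-1-one | COCOc1cc(OCOC)c(C(=O)C[C@@H](O[Si](C)(C)C(C)(C)C)c2cc3C=CC(C)(C)Oc3c(OCOC)c2)c(OCOC)c1 | intermediate
14 | (3R)-3-[(tert-butyldimethylsilyl)oxy]-1-[2-hydroxy-4,6-bis(methoxymethoxy)phenyl]-3-[8-(methoxymethoxy)-2,2-dimethyl-2H-chromen-6-yl]propan-1-one | COCOc1cc(O)c(C(=O)C[C@@H](O[Si](C)(C)C(C)(C)C)c2cc3C=CC(C)(C)Oc3c(OCOC)c2)c(OCOC)c1 | intermediate
15 | (3R)-3-hydroxy-1-[2-hydroxy-4,6-bis(methoxymethoxy)phenyl]-3-[8-(methoxymethoxy)-2,2-dimethyl-2H-chromen-6-yl]propan-1-one | COCOc1cc(O)c(C(=O)C[C@@H](O)c2cc3C=CC(C)(C)Oc3c(OCOC)c2)c(OCOC)c1 | intermediate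
16 | (2S)-5,7-bis(methoxymethoxy)-2-[8-(methoxymethoxy)-2,2-dimethyl-2H-chromen-6-yl]-2,3-dihydro-4H-chromen-4-one | COCOc1cc(OCOC)c2C(=O)C[C@@H](c3cc4C=CC(C)(C)Oc4c(OCOC)c3)Oc2c1 | intermediate
17 | (2S)-5,7-dihydroxy-2-(8-hydroxy-2,2-dimethyl-2H-chromen-6-yl)-2,3-dihydro-4H-chromen-4-one | CC1(C)C=Cc2cc([C@@H]3CC(=O)c4c(O)cc(O)cc4O3)cc(O)c2O1 | target

## Summary

Total steps: 13. Longest linear sequence: 12 (steps 1–7, then 9–13); step 8 is the one-step A-ring branch.

Three steps most likely to fail:

1. **Step 12 (Mitsunobu ring closure).** The carbinol is para-alkoxybenzylic, so partial SN1 leakage (loss of ee) or elimination to the chalcone is possible; ee of 16 must be checked by chiral HPLC. Fallback: create C2 by C–C rather than C–O bond formation, using Rh(I)/chiral-ligand asymmetric 1,4-addition of 8-(methoxymethoxy)-2,2-dimethyl-2H-chromen-6-ylboronic acid to 5,7-bis(methoxymethoxy)chromone, then the same deprotection.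
2. **Step 10 (removal of a single ortho-MOM).** It may stall, over-cleave, or disturb the benzylic silyl ether. Fallback: strip all aryl MOM groups from 13 under non-protic conditions (TMSOTf/2,2'-bipyridyl, then water), desilylate, and run the Mitsunobu closure on the free polyphenol, relying on intramolecularity; this also removes the need for step 13.
3. **Step 1 (regioselective mono-MOM protection via the dianion).** MOMCl is a very reactive electrophile, so 4-O and bis-alkylated products may form. Fallback: use a temporary group instead: selective 4-O-benzylation of the monoanion (K2CO3, BnBr), 3-O-MOM protection, then hydrogenolysis (H2, Pd/C) to reach 2 with unambiguous regiochemistry.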